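**Plan**

- Retrosynthesis: the C5–OH bond is cut first (back to a C5–F bond). Ring C is then cut at O1–C8a and at C3–C4, and the ring-B methyl ketone is cut last at its aryl–acetyl bond.
- Forward: acid 1 gives aroyl chloride 2, and arene 3 with acetyl chloride 4 gives ketone 5. Ketone 5 and chloride 2 give, through diketone 6, the 5-fluoroflavone 7. Fluoride 7 gives, through O-aryl hydroxamate 8, the target 9.
- Rings A and B are bought as benzenes; ring C is the only ring made, and it closes in step 3.
- Enabling feature: in ring A, C4a bears the C4 carbonyl and lies between the two oxygen-bearing carbons C5 and C8a. A symmetrical 2,6-difluoroaroyl unit, with each fluorine ortho to that carbonyl, can therefore deliver the O1–C8a bond in the ring closure and the C5–O bond afterwards.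
- Stereochemistry: the target has no stereocentre and no hindered axis, so nothing has to be controlled.

Key step: step 3

Remark: the target is achiral, so the request for a single enantiomer is met by the constitution alone. 1,2,3,4-Tetramethoxybenzene and 2,6-difluoro-4-methoxybenzoic acid are taken to be purchasable. Flavone numbering (O1, C2, C3, C4, C4a, C5–C8, C8a) is used throughout.

**Route**

Step 1
Reactants: 1 2,6-difluoro-4-methoxybenzoic acid
Product: 2 2,6-difluoro-4-methoxybenzoyl chloride
Conditions: (COCl)2 (1.3 equiv), DMF (cat.), CH2Cl2, 0 °C → rt; evaporated and used crude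
Reagents that add atoms: oxalyl chloride ClC(=O)C(Cl)=O
Why: Carboxylic acid to acyl chloride by nucleophilic acyl substitution through the catalytic Vilsmeier chloroiminium species, which should proceed cleanly on this electron-poor acid with only gaseous by-products and without touching the aryl fluorides or the methyl ether.

Step 2
Reactants: 3 1,2,3,4-tetramethoxybenzene; 4 acetyl chloride
Product: 5 1-(2,3,4,5-tetramethoxyphenyl)ethan-1-one
Conditions: AlCl3 (1.1 equiv), CH2Cl2, −10 → 0 °C; ice/1 M HCl quench
Reagents that add atoms: none
Why: Friedel–Crafts acylation, in which the acylium species should attack one of the two symmetry-equivalent free positions of 3 (each ortho to one methoxy group and para to another), the new acetyl group deactivates the ring against a second acylation, and the low temperature with only a slight excess of Lewis acid is chosen to leave the methoxy group ortho to the ketone intact.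

Step 3
Reactants: 5 1-(2,3,4,5-tetramethoxyphenyl)ethan-1-one; 2 2,6-difluoro-4-methoxybenzoyl chloride
Product: 7 5-fluoro-7-methoxy-2-(2,3,4,5-tetramethoxyphenyl)-4H-chromen-4-one, via β-diketone 6 (not isolated)
Conditions: LiHMDS (2.2 equiv), THF, −78 °C; then 2 (1.0 equiv), −78 → 0 °C; then DMPU, 65 °C
Reagents that add atoms: none
Why: This is a crossed Claisen-type C-acylation of a lithium enolate by an aroyl chloride followed by intramolecular nucleophilic aromatic substitution, the established one-flask way from ketone enolates and 2-fluorobenzoyl chlorides to chromones. The first equivalent of LiHMDS gives the lithium enolate of 5, which attacks the acyl carbon of 2 through carbon (C3–C4 bond), and the second equivalent at once deprotonates the much more acidic β-diketone 6, which shields it from further acylation. On warming with DMPU the lithium chelate is loosened and the enolate oxygen on the carbon bearing the tetramethoxyphenyl ring adds to a fluorine-bearing carbon ortho to the ketone; the Meisenheimer-type anion is stabilised as the enolate of the C4 carbonyl and expels fluoride as LiF (O1–C8a bond). Ring C thus closes by a 6-endo-trig addition–elimination at the F–C8a=C4a–C4=O vinylogous acyl fluoride unit, with rearomatisation of ring A. No stereocentre is formed. The step needs C- over O-acylation, which the tightly bound lithium enolate in THF at −78 °C should secure, and displacement of one fluoride only, which follows because the two fluorines are equivalent, the ring-closed product has no internal nucleophile left, and the amide base has by then been consumed as non-nucleophilic HN(SiMe3)2.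

Step 4
Reactants: 7 5-fluoro-7-methoxy-2-(2,3,4,5-tetramethoxyphenyl)-4H-chromen-4-one
Product: 9 5-hydroxy-7-methoxy-2-(2,3,4,5-tetramethoxyphenyl)-4H-chromen-4-one, via O-aryl acetohydroxamate 8 (not isolated)
Conditions: AcNHOH (3 equiv), K2CO3 (5 equiv), DMSO, 80 °C; then 1 M HCl
Reagents that add atoms: acetohydroxamic acid CC(=O)NO
Why: Nucleophilic aromatic substitution of the fluoride activated by the ortho (peri) C4 carbonyl, with the 7-methoxy group and O1 both meta to C5 and so not deactivating, by the acetohydroxamate oxygen, followed by base-induced Lossen-type fragmentation of 8 to the phenoxide and methyl isocyanate; the mild carbonate base should spare the pyranone ring and the methyl ethers, and the product is held as the hydrogen-bonded 5-hydroxy-4-ketone.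

**Compound list**

1 | 2,6-difluoro-4-methoxybenzoic acid | COc1cc(F)c(C(=O)O)c(F)c1 | starting material
2 | 2,6-difluoro-4-methoxybenzoyl chloride | COc1cc(F)c(C(Cl)=O)c(F)c1 | intermediate
3 | 1,2,3,4-tetramethoxybenzene | COc1ccc(OC)c(OC)c1OC | starting material
4 | acetyl chloride | CC(Cl)=O | starting material
5 | 1-(2,3,4,5-tetramethoxyphenyl)ethan-1-one | CC(=O)c1cc(OC)c(OC)c(OC)c1OC | intermediate
6 | 1-(2,6-difluoro-4-methoxyphenyl)-3-(2,3,4,5-tetramethoxyphenyl)propane-1,3-dione (present as its lithium enolate, not isolated) | COc1cc(F)c(C(=O)CC(=O)c2cc(OC)c(OC)c(OC)c2OC)c(F)c1 | intermediate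
7 | 5-fluoro-7-methoxy-2-(2,3,4,5-tetramethoxyphenyl)-4H-chromen-4-one | COc1cc(F)c2c(=O)cc(-c3cc(OC)c(OC)c(OC)c3OC)oc2c1 | intermediate
8 | N-{[7-methoxy-4-oxo-2-(2,3,4,5-tetramethoxyphenyl)-4H-chromen-5-yl]oxy}acetamide (not isolated) | CC(=O)NOc1cc(OC)cc2oc(-c3cc(OC)c(OC)c(OC)c3OC)cc(=O)c12 | intermediate
9 | 5-hydroxy-7-methoxy-2-(2,3,4,5-tetramethoxyphenyl)-4H-chromen-4-one | COc1cc(O)c2c(=O)cc(-c3cc(OC)c(OC)c(OC)c3OC)oc2c1 | target

**Step count and risks**

Total step count: 4. Longest linear sequence: 3 steps (steps 2, 3 and 4; step 1 feeds the convergent step 3).

Steps most likely to fail: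

1. Step 3. The enolate may be acylated at oxygen, or the diketonate may be acylated a second time during the addition. The ring closure may also be slow if the lithium diketonate stays locked in its chelated form, so that long heating lets external nucleophiles attack the activated C–F bonds. The fallback sets out from 5 and comes back at 7, and it forms the C3–C4 bond by aldol addition, so that O-acylation cannot arise. The lithium enolate of 5 (LDA, THF, −78 °C) would be added to purchased 2,6-difluoro-4-methoxybenzaldehyde to give racemic 3-(2,6-difluoro-4-methoxyphenyl)-3-hydroxy-1-(2,3,4,5-tetramethoxyphenyl)propan-1-one F1. Oxidation with Dess–Martin periodinane (CH2Cl2, rt) should give diketone 6, now isolated. K2CO3 in DMSO at 60 °C should then close ring C by the same fluoride displacement to 7.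

2. Step 4. The hydroxamate may add reversibly at C2 and open the pyranone ring in competition with attack at C5, or the reaction may stall at the O-aryl hydroxamate if the fragmentation is slow at the temperature the ring tolerates. The fallback sets out from 7 and comes back at 9, and it replaces the hydroxide surrogate by an alkoxide that reacts at low temperature and is removed reductively. Sodium benzyloxide (BnOH, NaH, THF, 0 °C → rt) should displace the fluoride to give 5-(benzyloxy)-7-methoxy-2-(2,3,4,5-tetramethoxyphenyl)-4H-chromen-4-one F2. Hydrogenolysis (H2, 1 atm, Pd/C, EtOAc) should then free the 5-hydroxyl; the C2=C3 bond of the flavone is expected to survive brief exposure.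

3. Step 2. Once the ketone has formed, aluminium chelated between the carbonyl and the ortho methoxy group may cleave that methyl ether, so that part of the material is lost as the ortho-hydroxy ketone. The fallback sets out from 3 and comes back at 5, and it avoids Lewis acids altogether. Bromination (NBS, MeCN, rt) should give 1-bromo-2,3,4,5-tetramethoxybenzene F3. Bromine–lithium exchange (n-BuLi, THF, −78 °C) and trapping of the aryllithium with N-methoxy-N-methylacetamide should give 5 after aqueous NH4Cl work-up.

Further compounds
F1 | step 3 | 3-(2,6-difluoro-4-methoxyphenyl)-3-hydroxy-1-(2,3,4,5-tetramethoxyphenyl)propan-1-one (racemic) | COc1cc(F)c(C(O)CC(=O)c2cc(OC)c(OC)c(OC)c2OC)c(F)c1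
F2 | step 4 | 5-(benzyloxy)-7-methoxy-2-(2,3,4,5-tetramethoxyphenyl)-4H-chromen-4-one | COc1cc(OCc2ccccc2)c2c(=O)cc(-c3cc(OC)c(OC)c(OC)c3OC)oc2c1
F3 | step 2 | 1-bromo-2,3,4,5-tetramethoxybenzene | COc1cc(Br)c(OC)c(OC)c1OC
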